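## Retrosynthetic overview

1. The target comes from a Schenck ene reaction of singlet oxygen with a Δ4(5) olefin, which installs C5–OOH and the C4=C15 methylene together. The olefin comes from a 3,8‑dioxo‑Δ4 enedione by double reduction, two site‑selective acylations and oxidation of C12.
2. The enedione comes from dehydration of a cis‑fused 5‑hydroxy‑3,8‑dione. That ketol is made by closing ring A at C1–C10 through a redox‑neutral cyclopropanol ring‑opening/6‑exo radical conjugate addition (key step).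
3. Enabling feature: the oxygens at C3 (ring A) and C8 (ring B) are 1,6‑related through C2–C1–C10–C9. C1–C10 therefore joins a C3 homoenolate (β‑keto radical from a cyclopropanol built of C1–C3) to C10, the β‑carbon of a ring B C8 enone. The tertiary C5–OH relays stereochemistry and then leaves to give the Δ4 alkene.
4. The cyclisation substrate comes from a propanoate aldol (C4–C5) and a Kulinkovich reaction on a carvone‑like enone. That enone comes from rhodium‑catalysed asymmetric alkenylation (C7) of the quinone monoketal of 4‑methoxy‑2‑methylphenol.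
5. Ring order: ring B is the aromatic ring of the phenol; ring A is formed last.

Key step: step 8

## Remarks and assumptions

- Eudesmane numbering (C1–C15) is used throughout; β means the face of the C10 methyl group.
- All intermediates between the aldol step and the dehydration step are mixtures of epimers at C4, written without configuration there; C4 becomes an alkene carbon in the dehydration.
- The sense of induction of (R)‑BINAP in step 4 is assumed by analogy with cyclohex‑2‑enone (it should give 5R, the 7R centre of the target); if the opposite sense is found, (S)‑BINAP is used.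

## Route

Step 1
Reactants: 1 2‑bromoprop‑2‑en‑1‑ol
Product: 2 tert‑butyl[(2‑bromoprop‑2‑en‑1‑yl)oxy]diphenylsilane
Conditions: TBDPSCl, imidazole, CH2Cl2, 0 °C to rt
Reagents that add atoms: tert‑butyl(chloro)diphenylsilane, CC(C)(C)[Si](Cl)(c1ccccc1)c1ccccc1
Why: Imidazole‑promoted silylation of a primary allylic alcohol should be clean, and the TBDPS ether is chosen because it must survive the mild acid of steps 7 and 9.

Step 2
Reactants: 2 tert‑butyl[(2‑bromoprop‑2‑en‑1‑yl)oxy]diphenylsilane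
Product: 3 tert‑butyldiphenyl{[2‑(4,4,5,5‑tetramethyl‑1,3,2‑dioxaborolan‑2‑yl)prop‑2‑en‑1‑yl]oxy}silane
Conditions: B2pin2, PdCl2(PPh3)2 (3 mol %), PPh3 (6 mol %), PhOK, toluene, 50 °C
Reagents that add atoms: bis(pinacolato)diboron, CC1(C)OB(OC1(C)C)B1OC(C)(C)C(C)(C)O1
Why: Miyaura borylation of a 1‑alkenyl bromide under phenoxide conditions proceeds by oxidative addition to zerovalent palladium and transmetalation, with the silyl ether inert.

Step 3
Reactants: 4 4‑methoxy‑2‑methylphenol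
Product: 5 4,4‑dimethoxy‑2‑methylcyclohexa‑2,5‑dien‑1‑one
Conditions: PhI(OAc)2, MeOH, 0 °C
Reagents that add atoms: methanol, CO
Why: Oxidative dearomatisation of a para‑methoxyphenol with PhI(OAc)2 in methanol gives the para‑quinone monoketal, methanol adding at the methoxy‑bearing carbon.

Step 4
Reactants: 5 4,4‑dimethoxy‑2‑methylcyclohexa‑2,5‑dien‑1‑one; 3 alkenylboronate
Product: 6 (5R)‑5‑{3‑[(tert‑butyldiphenylsilyl)oxy]prop‑1‑en‑2‑yl}‑4,4‑dimethoxy‑2‑methylcyclohex‑2‑en‑1‑one
Conditions: [RhCl(C2H4)2]2 (2.5 mol %), (R)‑BINAP (5.5 mol %), KOH (20 mol %), dioxane/H2O 10:1, 40 °C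
Reagents that add atoms: none
Why: In this Hayashi–Miyaura rhodium‑catalysed asymmetric 1,4‑addition the alkenylrhodium species should insert only the unsubstituted C6=C7 enone (the C9=C10 enone is blocked by its α‑methyl group), and the chiral bisphosphine sets C7 as R.

Step 5
Reactants: 6 ketal enone; 7 methyl propanoate
Product: 10 methyl 2‑[(1S,5R)‑5‑{3‑[(tert‑butyldiphenylsilyl)oxy]prop‑1‑en‑2‑yl}‑4,4‑dimethoxy‑2‑methyl‑1‑[(trimethylsilyl)oxy]cyclohex‑2‑en‑1‑yl]propanoate, via lithium enolate 8 (not isolated), via lithium aldolate 9 (not isolated)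
Conditions: LDA, THF, −78 °C; then 6, −78 °C; then TMSCl, −78 °C to 0 °C
Reagents that add atoms: chlorotrimethylsilane, C[Si](C)(C)Cl
Why: Kinetic 1,2‑addition of a lithium ester enolate (aldol addition) to this carvone‑like enone should occur axially on the face anti to the C7 substituent, as with carvone, placing the new C5–O bond cis to the side chain, and O‑silylation of the tertiary alkoxide blocks retro‑aldol cleavage.

Step 6
Reactants: 10 β‑silyloxy ester
Product: 11 1‑{1‑[(1S,5R)‑5‑{3‑[(tert‑butyldiphenylsilyl)oxy]prop‑1‑en‑2‑yl}‑4,4‑dimethoxy‑2‑methyl‑1‑[(trimethylsilyl)oxy]cyclohex‑2‑en‑1‑yl]ethyl}cyclopropan‑1‑ol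
Conditions: EtMgBr (3.5 equiv), Ti(OiPr)4 (30 mol %), THF, 0 °C to rt; aq NH4Cl
Reagents that add atoms: ethylmagnesium bromide, CC[Mg]Br
Why: In the Kulinkovich reaction the titanacyclopropane from EtMgBr and Ti(OiPr)4 adds twice to the ester carbonyl to give the cyclopropanol (C3, with C2 and C1 from the Grignard reagent), leaving ketal, silyl ethers and the 1,1‑disubstituted alkene untouched.

Step 7
Reactants: 11 cyclopropanol ketal
Product: 12 (4S,6R)‑6‑{3‑[(tert‑butyldiphenylsilyl)oxy]prop‑1‑en‑2‑yl}‑4‑hydroxy‑4‑[1‑(1‑hydroxycyclopropyl)ethyl]‑3‑methylcyclohex‑2‑en‑1‑one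
Conditions: oxalic acid (aq), THF, 0 °C to rt
Reagents that add atoms: water, O
Why: Mild acid hydrolysis of the allylic dimethyl ketal through its conjugated oxocarbenium ion should unveil the C8 enone and cleave the labile tertiary TMS ether, while the TBDPS ether and the cyclopropanol survive.

Step 8
Reactants: 12 enone cyclopropanol
Product: 13 (5S,7R,10R)‑12‑[(tert‑butyldiphenylsilyl)oxy]‑5‑hydroxyeudesm‑11(13)‑ene‑3,8‑dione (5β‑OH, cis‑fused)
Conditions: 9‑mesityl‑10‑methylacridinium tetrafluoroborate (5 mol %), 2,6‑lutidine (20 mol %), MeCN (0.01 M), 450 nm LEDs, rt, Ar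
Reagents that add atoms: none
Why: The excited acridinium oxidises the cyclopropanol (lutidine takes the proton), the cyclopropyloxy radical opens by strain‑driven β‑scission to the primary β‑keto radical at C1, this adds to C10, the β‑carbon of the C8 enone, and the C9 α‑keto radical is reduced by the acridinyl radical and protonated, so the step is a redox‑neutral isomerisation. The closest known reaction types are the oxidative or photoredox ring‑opening of cyclopropanols to β‑keto radicals with Giese addition to enones, and the 6‑exo radical cyclisation of tethered alkyl radicals onto 3‑methylcyclohex‑2‑enones that forms angular quaternary carbons. Ring A closes in the 6‑exo‑trig mode (C1 to C10, with C9 outside the new ring). The only new stereocentre, C10, is controlled by the C5 carbinol centre that carries the tether: C1 can only reach the enone face on which C4 stands and enters along the axial trajectory, which should give the cis‑fused ketol with the C10 methyl cis to C5–OH and cis to the C7 side chain. The step needs chemoselective oxidation of the cyclopropanol beside the tertiary C5 alcohol and the alkenes, secured by the low oxidation potential of the strained ring and its irreversible opening, and cyclisation ahead of hydrogen abstraction by the primary radical, secured by high dilution and the absence of a hydrogen donor. Regiochemistry is not at stake, because C10 is the only acceptor carbon within reach of a six‑membered transition state and both cyclopropane bonds are equivalent.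

Step 9
Reactants: 13 cis‑fused ketol
Product: 14 (7R,10R)‑12‑[(tert‑butyldiphenylsilyl)oxy]eudesma‑4,11(13)‑diene‑3,8‑dione
Conditions: p‑TsOH·H2O (10 mol %), toluene, 50 °C
Reagents that add atoms: none
Why: Acid‑catalysed β‑elimination of the tertiary ketol through the C3 enol (the aldol‑condensation dehydration of Robinson annulation ketols) should give the tetrasubstituted conjugated Δ4‑enone and erase the C4 and C5 stereocentres.

Step 10
Reactants: 14 enedione
Product: 15 (3S,7R,8R,10R)‑12‑[(tert‑butyldiphenylsilyl)oxy]eudesma‑4,11(13)‑diene‑3,8‑diol (3β,8β)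
Conditions: NaBH4, CeCl3·7H2O, MeOH, −40 °C to 0 °C
Reagents that add atoms: none
Why: In this Luche reduction hydride should add 1,2 to the enone along the axial α trajectory to give the pseudo‑equatorial 3β‑alcohol, and to the C8 ketone from the α face because the β face is blocked by the syn‑axial C10 methyl, giving the axial 8β‑alcohol.

Step 11
Reactants: 15 3β,8β‑diol
Product: 16 (3S,7R,8R,10R)‑12‑[(tert‑butyldiphenylsilyl)oxy]‑8‑hydroxyeudesma‑4,11(13)‑dien‑3‑yl 2‑methylpropanoate
Conditions: isobutyryl chloride (1.1 equiv), pyridine, CH2Cl2, −20 °C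
Reagents that add atoms: 2‑methylpropanoyl chloride, CC(C)C(Cl)=O
Why: Site‑selective acylation is expected because the pseudo‑equatorial allylic 3β‑OH is far more accessible than the axial 8β‑OH, which is 1,3‑diaxial to the C10 methyl and flanked by the C7 side chain.

Step 12
Reactants: 16 3‑isobutyrate
Product: 17 (3S,7R,8R,10R)‑8‑acetoxy‑12‑[(tert‑butyldiphenylsilyl)oxy]eudesma‑4,11(13)‑dien‑3‑yl 2‑methylpropanoate
Conditions: Ac2O, DMAP, Et3N, CH2Cl2, rt to 40 °C
Reagents that add atoms: acetic anhydride, CC(=O)OC(C)=O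
Why: DMAP‑catalysed acyl transfer should force the hindered axial 8β‑alcohol to its acetate.

Step 13
Reactants: 17 silyl ether diester
Product: 18 (3S,7R,8R,10R)‑8‑acetoxy‑12‑hydroxyeudesma‑4,11(13)‑dien‑3‑yl 2‑methylpropanoate
Conditions: HF·pyridine, pyridine, THF, 0 °C to rt
Reagents that add atoms: none
Why: Fluoride cleavage of the silyl ether under buffered conditions should neither transesterify nor migrate the two esters.

Step 14
Reactants: 18 primary allylic alcohol
Product: 19 (3S,7R,8R,10R)‑8‑acetoxy‑3‑(2‑methylpropanoyloxy)eudesma‑4,11(13)‑dien‑12‑oic acid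
Conditions: TEMPO (20 mol %), PhI(OAc)2, MeCN/H2O, rt
Reagents that add atoms: water, O
Why: Oxoammonium (TEMPO) oxidation in aqueous acetonitrile takes the primary allylic alcohol through the enal and its hydrate to the acrylic acid without touching the tetrasubstituted alkene or the esters.

Step 15
Reactants: 19 acrylic acid
Product: 20 methyl (3S,7R,8R,10R)‑8‑acetoxy‑3‑(2‑methylpropanoyloxy)eudesma‑4,11(13)‑dien‑12‑oate
Conditions: TMSCHN2, toluene/MeOH, 0 °C
Reagents that add atoms: (trimethylsilyl)diazomethane, C[Si](C)(C)C=[N+]=[N-]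
Why: Diazomethane‑type O‑methylation of the carboxylic acid under neutral conditions leaves the other esters intact.

Step 16
Reactants: 20 Δ4(5) olefin
Product: 21 methyl (3S,5S,7R,8R,10R)‑8‑acetoxy‑5‑hydroperoxy‑3‑(2‑methylpropanoyloxy)eudesma‑4(15),11(13)‑dien‑12‑oate
Conditions: O2, tetraphenylporphyrin (1 mol %), CH2Cl2, visible light, −20 °C
Reagents that add atoms: dioxygen, O=O
Why: In this Schenck ene reaction singlet oxygen should attack the tetrasubstituted Δ4 alkene from the α face (the β face is shielded by the C10 methyl), bond at C5 and abstract a C15 methyl hydrogen (methyl hydrogens are preferred over ring hydrogens in 1,2‑dialkylcyclohexenes, and the C3 hydrogen geminal to the acyloxy group is deactivated), giving the 5α‑hydroperoxide and the 4(15)‑methylene while the acrylate stays inert.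

## Compound list

1 | 2‑bromoprop‑2‑en‑1‑ol | C=C(Br)CO | starting material
2 | tert‑butyl[(2‑bromoprop‑2‑en‑1‑yl)oxy]diphenylsilane | C=C(Br)CO[Si](c1ccccc1)(c1ccccc1)C(C)(C)C | intermediate
3 | tert‑butyldiphenyl{[2‑(4,4,5,5‑tetramethyl‑1,3,2‑dioxaborolan‑2‑yl)prop‑2‑en‑1‑yl]oxy}silane | C=C(CO[Si](c1ccccc1)(c1ccccc1)C(C)(C)C)B1OC(C)(C)C(C)(C)O1 | intermediate
4 | 4‑methoxy‑2‑methylphenol | Cc1cc(OC)ccc1O | starting material
5 | 4,4‑dimethoxy‑2‑methylcyclohexa‑2,5‑dien‑1‑one | COC1(OC)C=CC(=O)C(C)=C1 | intermediate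
6 | (5R)‑5‑{3‑[(tert‑butyldiphenylsilyl)oxy]prop‑1‑en‑2‑yl}‑4,4‑dimethoxy‑2‑methylcyclohex‑2‑en‑1‑one | C=C(CO[Si](c1ccccc1)(c1ccccc1)C(C)(C)C)[C@H]1CC(=O)C(C)=CC1(OC)OC | intermediate
7 | methyl propanoate | CCC(=O)OC | starting material
8 | lithium enolate of methyl propanoate (not isolated) | CC=C(OC)O[Li] | intermediate
9 | lithium (1S,5R)‑alkoxide of the aldol adduct of 6 and 8 (not isolated) | C=C(CO[Si](c1ccccc1)(c1ccccc1)C(C)(C)C)[C@H]1C[C@](O[Li])(C(C)C(=O)OC)C(C)=CC1(OC)OC | intermediate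
10 | methyl 2‑[(1S,5R)‑5‑{3‑[(tert‑butyldiphenylsilyl)oxy]prop‑1‑en‑2‑yl}‑4,4‑dimethoxy‑2‑methyl‑1‑[(trimethylsilyl)oxy]cyclohex‑2‑en‑1‑yl]propanoate (C4 epimers) | C=C(CO[Si](c1ccccc1)(c1ccccc1)C(C)(C)C)[C@H]1C[C@](O[Si](C)(C)C)(C(C)C(=O)OC)C(C)=CC1(OC)OC | intermediate
11 | 1‑{1‑[(1S,5R)‑5‑{3‑[(tert‑butyldiphenylsilyl)oxy]prop‑1‑en‑2‑yl}‑4,4‑dimethoxy‑2‑methyl‑1‑[(trimethylsilyl)oxy]cyclohex‑2‑en‑1‑yl]ethyl}cyclopropan‑1‑ol (C4 epimers) | C=C(CO[Si](c1ccccc1)(c1ccccc1)C(C)(C)C)[C@H]1C[C@](O[Si](C)(C)C)(C(C)C2(O)CC2)C(C)=CC1(OC)OC | intermediate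
12 | (4S,6R)‑6‑{3‑[(tert‑butyldiphenylsilyl)oxy]prop‑1‑en‑2‑yl}‑4‑hydroxy‑4‑[1‑(1‑hydroxycyclopropyl)ethyl]‑3‑methylcyclohex‑2‑en‑1‑one (C4 epimers) | C=C(CO[Si](c1ccccc1)(c1ccccc1)C(C)(C)C)[C@H]1C[C@](O)(C(C)C2(O)CC2)C(C)=CC1=O | intermediate
13 | (5S,7R,10R)‑12‑[(tert‑butyldiphenylsilyl)oxy]‑5‑hydroxyeudesm‑11(13)‑ene‑3,8‑dione (5β‑OH, cis‑fused, C4 epimers) | C=C(CO[Si](c1ccccc1)(c1ccccc1)C(C)(C)C)[C@H]1C[C@]2(O)C(C)C(=O)CC[C@]2(C)CC1=O | intermediate
14 | (7R,10R)‑12‑[(tert‑butyldiphenylsilyl)oxy]eudesma‑4,11(13)‑diene‑3,8‑dione | C=C(CO[Si](c1ccccc1)(c1ccccc1)C(C)(C)C)[C@H]1CC2=C(C)C(=O)CC[C@]2(C)CC1=O | intermediate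
15 | (3S,7R,8R,10R)‑12‑[(tert‑butyldiphenylsilyl)oxy]eudesma‑4,11(13)‑diene‑3,8‑diol | C=C(CO[Si](c1ccccc1)(c1ccccc1)C(C)(C)C)[C@H]1CC2=C(C)[C@@H](O)CC[C@]2(C)C[C@H]1O | intermediate
16 | (3S,7R,8R,10R)‑12‑[(tert‑butyldiphenylsilyl)oxy]‑8‑hydroxyeudesma‑4,11(13)‑dien‑3‑yl 2‑methylpropanoate | C=C(CO[Si](c1ccccc1)(c1ccccc1)C(C)(C)C)[C@H]1CC2=C(C)[C@@H](OC(=O)C(C)C)CC[C@]2(C)C[C@H]1O | intermediate
17 | (3S,7R,8R,10R)‑8‑acetoxy‑12‑[(tert‑butyldiphenylsilyl)oxy]eudesma‑4,11(13)‑dien‑3‑yl 2‑methylpropanoate | C=C(CO[Si](c1ccccc1)(c1ccccc1)C(C)(C)C)[C@H]1CC2=C(C)[C@@H](OC(=O)C(C)C)CC[C@]2(C)C[C@H]1OC(C)=O | intermediate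
18 | (3S,7R,8R,10R)‑8‑acetoxy‑12‑hydroxyeudesma‑4,11(13)‑dien‑3‑yl 2‑methylpropanoate | C=C(CO)[C@H]1CC2=C(C)[C@@H](OC(=O)C(C)C)CC[C@]2(C)C[C@H]1OC(C)=O | intermediate
19 | (3S,7R,8R,10R)‑8‑acetoxy‑3‑(2‑methylpropanoyloxy)eudesma‑4,11(13)‑dien‑12‑oic acid | C=C(C(=O)O)[C@H]1CC2=C(C)[C@@H](OC(=O)C(C)C)CC[C@]2(C)C[C@H]1OC(C)=O | intermediate
20 | methyl (3S,7R,8R,10R)‑8‑acetoxy‑3‑(2‑methylpropanoyloxy)eudesma‑4,11(13)‑dien‑12‑oate | C=C(C(=O)OC)[C@H]1CC2=C(C)[C@@H](OC(=O)C(C)C)CC[C@]2(C)C[C@H]1OC(C)=O | intermediate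
21 | methyl (3S,5S,7R,8R,10R)‑8‑acetoxy‑5‑hydroperoxy‑3‑(2‑methylpropanoyloxy)eudesma‑4(15),11(13)‑dien‑12‑oate | C=C(C(=O)OC)[C@H]1C[C@@]2(OO)C(=C)[C@@H](OC(=O)C(C)C)CC[C@]2(C)C[C@H]1OC(C)=O | target

## Step count and risks

Total step count: 16. Longest linear sequence: 15 steps (steps 1, 2 and 4 to 16).

**Step 8 (key step).** The primary C1 radical may be quenched by hydrogen abstraction before it adds to the fully substituted C10, or the photocatalyst may oxidise other sites. The fallback sets out from 12 and returns at 13. The cyclopropanol of 12 is opened with N‑iodosuccinimide (CH2Cl2, 0 °C, electrophilic ring‑opening of a cyclopropanol) to the β‑iodo ketone F1. F1 is then cyclised by the tin hydride method (Bu3SnH, AIBN, benzene, 80 °C, slow addition). Iodine abstraction generates the same C1 radical without any oxidant, and the stannane delivers hydrogen to the C9 radical, which should give 13.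

**Step 16.** Hydrogen abstraction may occur at C6 instead of C15 (giving the 4‑hydroperoxy‑5‑ene), or oxygen may attack from the β face. The fallback sets out from 20 and ends at 21.
- Epoxidation with mCPBA (CH2Cl2, NaHCO3, 0 °C) from the α face should give the 4α,5α‑epoxide F2.
- Base‑induced epoxide to allylic alcohol isomerisation with Et2Al(TMP) (diethylaluminium 2,2,6,6‑tetramethylpiperidide, toluene, 0 °C) removes a proton from the unhindered C15 methyl and should give the 5α‑hydroxy‑4(15)‑ene F3.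
- Acid‑catalysed perhydrolysis of this tertiary allylic alcohol (50% H2O2, cat. H2SO4, THF, 0 °C) through the allyl cation, captured at the tertiary carbon anti to the C10 methyl, should give 21.

**Step 6.** Addition of the titanacyclopropane to the hindered α‑branched ester may be slow, or the TMS group may be lost with retro‑aldol cleavage. The fallback sets out from 6 and returns at 12.
- The addition of step 5 is run with the lithium enolate of N‑methoxy‑N‑methylpropanamide (LDA, THF, −78 °C, then TMSCl) to give the Weinreb amide F4.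
- MeMgBr (THF, 0 °C) gives the methyl ketone F5.
- LDA/TMSCl (−78 °C) gives the terminal silyl enol ether F6.
- Furukawa–Simmons–Smith cyclopropanation of the electron‑rich enol ether (Et2Zn, CH2I2, CH2Cl2, 0 °C) gives the cyclopropyl silyl ether F7.
- The hydrolysis conditions of step 7 then remove the ketal and both TMS groups to give 12.

## Further compounds

F1 | step 8 | (4S,6R)‑6‑{3‑[(tert‑butyldiphenylsilyl)oxy]prop‑1‑en‑2‑yl}‑4‑hydroxy‑4‑(5‑iodo‑3‑oxopentan‑2‑yl)‑3‑methylcyclohex‑2‑en‑1‑one | C=C(CO[Si](c1ccccc1)(c1ccccc1)C(C)(C)C)[C@H]1C[C@](O)(C(C)C(=O)CCI)C(C)=CC1=O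
F2 | step 16 | methyl 8β‑acetoxy‑4α,5α‑epoxy‑3β‑(2‑methylpropanoyloxy)eudesm‑11(13)‑en‑12‑oate | C=C(C(=O)OC)[C@H]1C[C@@]2(O3)[C@@]3(C)[C@@H](OC(=O)C(C)C)CC[C@]2(C)C[C@H]1OC(C)=O
F3 | step 16 | methyl 8β‑acetoxy‑5α‑hydroxy‑3β‑(2‑methylpropanoyloxy)eudesma‑4(15),11(13)‑dien‑12‑oate | C=C(C(=O)OC)[C@H]1C[C@@]2(O)C(=C)[C@@H](OC(=O)C(C)C)CC[C@]2(C)C[C@H]1OC(C)=O
F4 | step 6 | 2‑[(1S,5R)‑5‑{3‑[(tert‑butyldiphenylsilyl)oxy]prop‑1‑en‑2‑yl}‑4,4‑dimethoxy‑2‑methyl‑1‑[(trimethylsilyl)oxy]cyclohex‑2‑en‑1‑yl]‑N‑methoxy‑N‑methylpropanamide | C=C(CO[Si](c1ccccc1)(c1ccccc1)C(C)(C)C)[C@H]1C[C@](O[Si](C)(C)C)(C(C)C(=O)N(C)OC)C(C)=CC1(OC)OC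
F5 | step 6 | 3‑[(1S,5R)‑5‑{3‑[(tert‑butyldiphenylsilyl)oxy]prop‑1‑en‑2‑yl}‑4,4‑dimethoxy‑2‑methyl‑1‑[(trimethylsilyl)oxy]cyclohex‑2‑en‑1‑yl]butan‑2‑one | C=C(CO[Si](c1ccccc1)(c1ccccc1)C(C)(C)C)[C@H]1C[C@](O[Si](C)(C)C)(C(C)C(C)=O)C(C)=CC1(OC)OC
F6 | step 6 | trimethylsilyl enol ether of F5 (terminal, but‑1‑en‑2‑yl) | C=C(CO[Si](c1ccccc1)(c1ccccc1)C(C)(C)C)[C@H]1C[C@](O[Si](C)(C)C)(C(C)C(=C)O[Si](C)(C)C)C(C)=CC1(OC)OC
F7 | step 6 | trimethylsilyl ether of cyclopropanol 11 (bis‑TMS ether) | C=C(CO[Si](c1ccccc1)(c1ccccc1)C(C)(C)C)[C@H]1C[C@](O[Si](C)(C)C)(C(C)C2(O[Si](C)(C)C)CC2)C(C)=CC1(OC)OC
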